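All constants are assumed; the result is computed.

I read this flask at 6.0 min and want one number for what stands in it then.

solid substrate 0.50 M; solid reagent 0.450 M; time 6.0 min

1. amount of target and crystals together at 6.0 min, in percent of the solid substrate charged
2. concentration of dissolved substrate in solution at 6.0 min, in percent of saturation

- for target the crystals are counted in
- as a solid, counted per litre of solution: solid substrate, crystals, solid reagent
- at the start none of the solid substrate is in solution
- at the start none of the solid reagent is in solution
- dissolved substrate means what is dissolved; the solid is not counted in it
- run time (flask): 6.0 min

    solid substrate ⇌ dissolved substrate, rate k1*(cs1 - [dissolved substrate]) while solid is left; crystals form when [dissolved substrate] > cs1 (cs1 = 0.27 M, k1 = 7.61 min⁻¹)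
    dissolved substrate + partner → target (k2 = 16.8 L mol⁻¹ min⁻¹)
    crystals ⇌ target, rate k3*(cs3 - [target]) while solid is left; crystals form when [target] > cs3 (cs3 = 7.1 mM, k3 = 5.56 min⁻¹)
    partner ⇌ dormant form (K4 = 2.86, k4 = 0.225 min⁻¹)
    solid reagent ⇌ partner, rate k5*(cs5 - [partner]) while solid is left; crystals form when [partner] > cs5 (cs5 = 0.10 M, k5 = 3.88 min⁻¹)

1. Late end: each partner takes one dissolved substrate, and the solid reagent is charged at 0.900 of the solid substrate, so it is the limiting reagent.

2. Early end: into a solution kept empty, dissolving could deliver 2466% of the charge by 6.0 min, far more than the charge, so while solid lasts I take dissolved substrate to stand at its solubility. A partner then reacts at 4.54 min⁻¹ and turns dormant at 0.225 min⁻¹, much more slowly, so a share of 4.73% strays.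

3. Joined, the ends give 85.7%: the reach, the equivalents of solid reagent times the share of partner that reacts. I expect that fraction of the charge as target and crystals.

4. Is one number enough? With partner held where supply equals use, the solid reagent lasts about 2.15 min, shorter than the run. By its reverse step alone, dormant form returns with a half-life of 8.81 min, longer than the run. I leave out this return, and also the fall of dissolved substrate below solubility late on.

5. I expect the remaining 14.3% of the charge to stay dissolved, below saturation, at 26.4% of saturation.

The forecast gives 86% (82% to 89%) and 26% (22% to 33%), holding that “the partner held in the dormant form stays unreacted”.

The flask gives 85.4% and 27.1%.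

The reach of 85.7% stands 0.30 percentage points above the yield of this flask. The neighbouring flask is charged with 0.27 M of solid reagent, all else as in the recipe. Its equivalents are 0.540, and the same reacting share makes its reach 51.4%. That neighbour gives 52.0%. At the end of it, 0.069% of its solid reagent is still there, solid or dissolved, and 48% of its solid substrate.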